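The pyran ring of the lower flavan unit (O1, C2, C3, C4, C4a, C8a) is made from a 2,3-dihydrobenzofuran. In cis-alcohol 7 the electron-rich ring A is bonded through C4a to the future C3, and the hydroxymethyl carbon is the future C4. On solvolysis of its mesylate, C4a, activated by its two ortho oxygens and one para oxygen, migrates from C3 to C4 through a phenonium ion and water enters C3 with inversion: the five-membered ring becomes the 2,3-cis chroman-3-ol in one operation. The precursor comes from an enantioselective rhodium-carbenoid C–H insertion; Friedel–Crafts union at C8 with a gallocatechin C4 cation and hydrogenolysis finish the route.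

Key step: step 6

Assumption: (+)-gallocatechin (11) and 3,4-bis(benzyloxy)benzyl chloride (2) are taken as purchasable, and the enantiomer of Rh2(PTTL)4 that leads to the (2S,3R)-cis ester 6 is assigned by a test reaction.

Step 1
Reactants: 1 2',4',6'-trihydroxyacetophenone; 2 3,4-bis(benzyloxy)benzyl chloride (3.3 equiv in all; three molecules enter the product)
Product: 3 1-[2,4,6-tris({[3,4-bis(benzyloxy)phenyl]methoxy})phenyl]ethan-1-one
Conditions: K2CO3 (4 equiv), KI (cat.), DMF, 70 °C
Reagents that add atoms: benzylic chloride 2 (second equivalent), ClCc1ccc(OCc2ccccc2)c(OCc2ccccc2)c1; benzylic chloride 2 (third equivalent), ClCc1ccc(OCc2ccccc2)c(OCc2ccccc2)c1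
Why: Threefold Williamson ether synthesis, one molecule of 2 per phenol, in which the acetyl group damps C-alkylation of the phloroglucinol ring and heating with iodide catalysis also etherifies the hydrogen-bonded ortho hydroxyl, so that one benzyl-type group can later become ring B and the other two serve as hydrogenolysable protecting groups.

Step 2
Reactants: 3 the triether ketone
Product: 4 methyl 2-[2,4,6-tris({[3,4-bis(benzyloxy)phenyl]methoxy})phenyl]acetate
Conditions: Tl(NO3)3·3H2O (1.1 equiv), MeOH/HC(OMe)3 (1:1), 0 °C to rt, short reaction time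
Reagents that add atoms: methanol, CO; trimethyl orthoformate, COC(OC)OC
Why: Oxidative 1,2-aryl migration of an aryl methyl ketone by trivalent thallium, in which the enol ether formed in methanol/orthoformate is oxythallated, the very electron-rich aryl group shifts to the former methyl carbon as monovalent thallium leaves, and the dialkoxycarbenium ion collapses to the methyl arylacetate.

Step 3
Reactants: 4 the methyl arylacetate
Product: 5 methyl 2-diazo-2-[2,4,6-tris({[3,4-bis(benzyloxy)phenyl]methoxy})phenyl]acetate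
Conditions: p-ABSA (1.3 equiv), DBU, MeCN, 0 °C to rt
Reagents that add atoms: 4-acetamidobenzenesulfonyl azide (p-ABSA), CC(=O)Nc1ccc(cc1)S(=O)(=O)N=[N+]=[N-]
Why: Regitz diazo transfer to the ester enolate of the benzylic methylene.

Step 4
Reactants: 5 the aryl diazoacetate
Product: 6 methyl (2S,3R)-2-[3,4-bis(benzyloxy)phenyl]-4,6-bis{[3,4-bis(benzyloxy)phenyl]methoxy}-2,3-dihydro-1-benzofuran-3-carboxylate (2,3-cis)
Conditions: Rh2(PTTL)4 [dirhodium tetrakis(N-phthaloyl-tert-leucinate)] (1 mol %) of the sense that gives the (2S,3R)-ester, toluene, −60 °C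
Reagents that add atoms: none
Why: Enantioselective intramolecular 1,5 C–H insertion of the divalent rhodium donor/acceptor carbenoid into a benzylic ether C–H bond, in which the two ortho ethers are equivalent so that either gives the same product, the chiral carboxylate ligands select one enantiotopic hydrogen (C2, S) and the concerted insertion closes the five-membered ring to the kinetic 2,3-cis isomer (C3, R).

Step 5
Reactants: 6 the cis ester
Product: 7 [(2S,3S)-2-[3,4-bis(benzyloxy)phenyl]-4,6-bis{[3,4-bis(benzyloxy)phenyl]methoxy}-2,3-dihydro-1-benzofuran-3-yl]methanol (2,3-cis)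
Conditions: i-Bu2AlH (3 equiv), CH2Cl2, −78 to −40 °C; aq. potassium sodium tartrate
Reagents that add atoms: none
Why: Hydride reduction of the ester to the primary alcohol at low temperature, where the C3 hydrogen is not enolised, so the cis relationship set in step 4 is kept.

Step 6
Reactants: 7 the cis hydroxymethyl dihydrobenzofuran
Product: 10 (2R,3R)-2-[3,4-bis(benzyloxy)phenyl]-5,7-bis{[3,4-bis(benzyloxy)phenyl]methoxy}-3,4-dihydro-2H-1-benzopyran-3-ol, via primary mesylate 8 (not isolated), via bridged phenonium mesylate 9 (not isolated)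
Conditions: (MeSO2)2O, i-Pr2NEt, CH2Cl2, −20 °C; then solvent exchange to (CF3)2CHOH/H2O (4:1), 2,6-lutidine, 0 to 40 °C
Reagents that add atoms: water, O
Why: The primary mesylate 8 ionises with participation of ring A: the ipso carbon C4a, which carries oxygen at both ortho positions and at the para position, attacks the CH2 carbon from the rear (3-exo-tet closure of a three-membered ring) and gives the bridged phenonium ion 9, in which C4a is bonded to both the old ring carbon (future C3) and the old exocyclic carbon (future C4). Water opens the three-membered ring at the secondary carbon anti to C4a, which cleaves the bond shared by the three- and five-membered rings and leaves the six-membered O1–C2–C3–C4–C4a–C8a ring, which therefore arises by enlargement and not by a closure of its own. The closest known reaction type is the solvolytic Wagner–Meerwein 1,2-aryl shift through a phenonium ion, as in the ring enlargement of 9-fluorenylmethanol to phenanthrene. C3 is set stereospecifically by inversion, so the cis precursor (CH2 and aryl on the same face) gives the 2,3-cis alcohol (3R), while C2 is untouched and is called 2R only because the ranking of its substituents changes. The step needs attack at C3 instead of at the primary carbon or loss of a proton: the secondary carbon bears more positive charge, its opening relieves the strain of the fused bicycle, and buffered aqueous (CF3)2CHOH offers water as the only competent nucleophile.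

Step 7
Reactants: 11 (+)-gallocatechin
Product: 12 5,7,3',4',5'-penta-O-benzyl-(+)-gallocatechin
Conditions: BnBr (5.5 equiv), K2CO3, DMF, 0 °C to rt, argon
Reagents that add atoms: benzyl bromide, BrCc1ccccc1
Why: Williamson O-benzylation of the five phenols, which carbonate deprotonates while the secondary C3 hydroxyl stays free.

Step 8
Reactants: 12 penta-O-benzyl-gallocatechin
Product: 13 (2R,3S,4S)-5,7-bis(benzyloxy)-4-(2-ethoxyethoxy)-2-[3,4,5-tris(benzyloxy)phenyl]-3,4-dihydro-2H-1-benzopyran-3-ol (4β ether, cis to the C3 hydroxyl)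
Conditions: DDQ (2 equiv), EtOCH2CH2OH (5 equiv), CH2Cl2, rt
Reagents that add atoms: 2-ethoxyethanol, CCOCCO
Why: Oxidative benzylic functionalisation in which DDQ abstracts hydride from C4 to give a cation stabilised by the ring A oxygens and the alcohol adds anti to the C2 aryl group (4S), a configuration that is erased again on ionisation in step 9.

Step 9
Reactants: 13 the C4 ether (electrophile); 10 the protected epicatechin (2.5 equiv, excess recovered)
Product: 14 5,7,3',4',5'-penta-O-benzyl-(+)-gallocatechin-(4α→8)-[3',4'-di-O-benzyl-5,7-bis-O-(3,4-bis(benzyloxy)benzyl)-(−)-epicatechin]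
Conditions: Me3SiOTf (0.2 equiv), CH2Cl2, −78 °C
Reagents that add atoms: none
Why: Lewis acid ionisation of the C4 ether and Friedel–Crafts alkylation of ring A of 10 at C8 (less hindered than C6, which lies between two benzyl-type ethers), the arene adding to the 2,3-trans cation anti to the C3 hydroxyl, which sets C4 as S (4α, 3,4-trans).

Step 10
Reactants: 14 the protected dimer
Product: 15 (+)-gallocatechin-(4α→8)-(−)-epicatechin (target)
Conditions: H2 (1 atm), Pd(OH)2/C, THF/MeOH/H2O (20:20:1), rt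
Reagents that add atoms: none
Why: Hydrogenolysis of all thirteen benzylic aryl ether bonds (the two ring A ethers of the lower unit lose their own benzyl groups and their benzylic C–O bond alike), while the interflavan bond and the ring C2–O1 bonds should survive these mild conditions.

Compound list
1 | 2',4',6'-trihydroxyacetophenone | CC(=O)c1c(O)cc(O)cc1O | starting material
2 | 3,4-bis(benzyloxy)benzyl chloride | ClCc1ccc(OCc2ccccc2)c(OCc2ccccc2)c1 | starting material
3 | 1-[2,4,6-tris({[3,4-bis(benzyloxy)phenyl]methoxy})phenyl]ethan-1-one | CC(=O)c1c(OCc2ccc(OCc3ccccc3)c(OCc3ccccc3)c2)cc(OCc2ccc(OCc3ccccc3)c(OCc3ccccc3)c2)cc1OCc1ccc(OCc2ccccc2)c(OCc2ccccc2)c1 | intermediate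
4 | methyl 2-[2,4,6-tris({[3,4-bis(benzyloxy)phenyl]methoxy})phenyl]acetate | COC(=O)Cc1c(OCc2ccc(OCc3ccccc3)c(OCc3ccccc3)c2)cc(OCc2ccc(OCc3ccccc3)c(OCc3ccccc3)c2)cc1OCc1ccc(OCc2ccccc2)c(OCc2ccccc2)c1 | intermediate
5 | methyl 2-diazo-2-[2,4,6-tris({[3,4-bis(benzyloxy)phenyl]methoxy})phenyl]acetate | COC(=O)C(=[N+]=[N-])c1c(OCc2ccc(OCc3ccccc3)c(OCc3ccccc3)c2)cc(OCc2ccc(OCc3ccccc3)c(OCc3ccccc3)c2)cc1OCc1ccc(OCc2ccccc2)c(OCc2ccccc2)c1 | intermediate
6 | methyl (2S,3R)-2-[3,4-bis(benzyloxy)phenyl]-4,6-bis{[3,4-bis(benzyloxy)phenyl]methoxy}-2,3-dihydro-1-benzofuran-3-carboxylate (cis) | COC(=O)[C@@H]1c2c(OCc3ccc(OCc4ccccc4)c(OCc4ccccc4)c3)cc(OCc3ccc(OCc4ccccc4)c(OCc4ccccc4)c3)cc2O[C@@H]1c1ccc(OCc2ccccc2)c(OCc2ccccc2)c1 | intermediate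
7 | [(2S,3S)-2-[3,4-bis(benzyloxy)phenyl]-4,6-bis{[3,4-bis(benzyloxy)phenyl]methoxy}-2,3-dihydro-1-benzofuran-3-yl]methanol (cis) | OC[C@@H]1c2c(OCc3ccc(OCc4ccccc4)c(OCc4ccccc4)c3)cc(OCc3ccc(OCc4ccccc4)c(OCc4ccccc4)c3)cc2O[C@@H]1c1ccc(OCc2ccccc2)c(OCc2ccccc2)c1 | intermediate
8 | methanesulfonate of 7, (2S,3S) | CS(=O)(=O)OC[C@@H]1c2c(OCc3ccc(OCc4ccccc4)c(OCc4ccccc4)c3)cc(OCc3ccc(OCc4ccccc4)c(OCc4ccccc4)c3)cc2O[C@@H]1c1ccc(OCc2ccccc2)c(OCc2ccccc2)c1 | intermediate (not isolated)
9 | bridged phenonium ion (spiro cyclopropane on C4a, drawn as the para-oxocarbenium form), mesylate salt | C1[C@H]2[C@@H](c3ccc(OCc4ccccc4)c(OCc4ccccc4)c3)OC3=CC(=[O+]Cc4ccc(OCc5ccccc5)c(OCc5ccccc5)c4)C=C(OCc4ccc(OCc5ccccc5)c(OCc5ccccc5)c4)[C@]123.CS(=O)(=O)[O-] | intermediate (not isolated)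
10 | (2R,3R)-2-[3,4-bis(benzyloxy)phenyl]-5,7-bis{[3,4-bis(benzyloxy)phenyl]methoxy}-3,4-dihydro-2H-1-benzopyran-3-ol (cis; protected (−)-epicatechin) | O[C@@H]1Cc2c(OCc3ccc(OCc4ccccc4)c(OCc4ccccc4)c3)cc(OCc3ccc(OCc4ccccc4)c(OCc4ccccc4)c3)cc2O[C@@H]1c1ccc(OCc2ccccc2)c(OCc2ccccc2)c1 | intermediate
11 | (+)-gallocatechin, (2R,3S) | O[C@H]1Cc2c(O)cc(O)cc2O[C@@H]1c1cc(O)c(O)c(O)c1 | starting material
12 | 5,7,3',4',5'-penta-O-benzyl-(+)-gallocatechin | O[C@H]1Cc2c(OCc3ccccc3)cc(OCc3ccccc3)cc2O[C@@H]1c1cc(OCc2ccccc2)c(OCc2ccccc2)c(OCc2ccccc2)c1 | intermediate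
13 | (2R,3S,4S)-5,7-bis(benzyloxy)-4-(2-ethoxyethoxy)-2-[3,4,5-tris(benzyloxy)phenyl]-3,4-dihydro-2H-1-benzopyran-3-ol | O[C@H]1[C@@H](OCCOCC)c2c(OCc3ccccc3)cc(OCc3ccccc3)cc2O[C@@H]1c1cc(OCc2ccccc2)c(OCc2ccccc2)c(OCc2ccccc2)c1 | intermediate
14 | protected dimer: upper unit (2R,3S,4S) penta-O-benzyl-gallocatechin joined 4α→8 to lower unit (2R,3R) as in 10 | c1ccccc1COc1cc(OCc3ccccc3)c2c(c1)O[C@H](c1cc(OCc3ccccc3)c(OCc3ccccc3)c(OCc3ccccc3)c1)[C@@H](O)[C@@H]2c1c(OCc3ccc(OCc4ccccc4)c(OCc4ccccc4)c3)cc(OCc3ccc(OCc4ccccc4)c(OCc4ccccc4)c3)c2c1O[C@H](c1ccc(OCc3ccccc3)c(OCc3ccccc3)c1)[C@H](O)C2 | intermediate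
15 | (+)-gallocatechin-(4α→8)-(−)-epicatechin | Oc1cc(O)c2c(c1)O[C@H](c1cc(O)c(O)c(O)c1)[C@@H](O)[C@@H]2c1c(O)cc(O)c2c1O[C@H](c1ccc(O)c(O)c1)[C@H](O)C2 | target

Total step count: 10. Longest linear sequence: 8 steps (steps 1–6, 9, 10).

Steps most likely to fail

Step 6. The bridged cation may be captured by water at the exocyclic carbon, which returns the five-membered ring, or it may lose a proton to flavenes; ion-pair return during the aprotic activation stage can also divert material. The fallback runs the same ring enlargement as a Demjanov rearrangement, in which dinitrogen leaves irreversibly in water. It sets out from ester 6. Aminolysis with the aluminium amide from Me3Al and NH4Cl (toluene, 50 °C) should give (2S,3R)-2-[3,4-bis(benzyloxy)phenyl]-4,6-bis{[3,4-bis(benzyloxy)phenyl]methoxy}-2,3-dihydro-1-benzofuran-3-carboxamide F1. Reduction with LiAlH4 (THF, 50 °C) should give the cis (2S,3S)-3-(aminomethyl) compound F2. Diazotisation with NaNO2 in aqueous acetic acid at 0 °C should give the (2S,3S)-3-(diazoniomethyl) acetate F3, which loses nitrogen with migration of C4a and is captured by water at C3, coming back to the route at 10.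

Step 4. Discrimination between the enantiotopic benzylic hydrogens may be weak, because the two ortho substituents twist the aryl group out of the carbenoid plane. The fallback is classical resolution instead of catalyst control. It sets out from alcohol 7 of insufficient enantiomeric purity. Esterification with (S)-O-acetylmandelic acid (EDC, cat. DMAP, CH2Cl2, 0 °C) should give the (2S,3S)-alcohol (S)-O-acetylmandelate F4, together with the mirror-image (2R,3R)-alcohol (S)-O-acetylmandelate F5, which is removed by crystallisation or chromatography. Methanolysis of F4 (K2CO3, MeOH/THF) comes back to the route at 7.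

Step 9. The arene may attack the cation from the wrong face (4β), the product may be alkylated further to oligomers, and the acid may cleave the electron-rich benzyl-type ethers of 10. The fallback is neighbouring-group control. It sets out from 13. Acetylation (Ac2O, pyridine, cat. DMAP) should give the (2R,3S,4S) 3-O-acetate F6. Under the same Lewis acid at −78 °C the acetoxy group bridges to C4 on the β face, so 10 can only enter from the α face, which should give the 3-O-acetyl protected dimer F7. Methanolysis of the acetate (K2CO3, MeOH/THF) comes back to the route at 14.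

Further compounds
F1 | step 6 | (2S,3R)-2-[3,4-bis(benzyloxy)phenyl]-4,6-bis{[3,4-bis(benzyloxy)phenyl]methoxy}-2,3-dihydro-1-benzofuran-3-carboxamide | NC(=O)[C@@H]1c2c(OCc3ccc(OCc4ccccc4)c(OCc4ccccc4)c3)cc(OCc3ccc(OCc4ccccc4)c(OCc4ccccc4)c3)cc2O[C@@H]1c1ccc(OCc2ccccc2)c(OCc2ccccc2)c1
F2 | step 6 | [(2S,3S)-2-[3,4-bis(benzyloxy)phenyl]-4,6-bis{[3,4-bis(benzyloxy)phenyl]methoxy}-2,3-dihydro-1-benzofuran-3-yl]methanamine | NC[C@@H]1c2c(OCc3ccc(OCc4ccccc4)c(OCc4ccccc4)c3)cc(OCc3ccc(OCc4ccccc4)c(OCc4ccccc4)c3)cc2O[C@@H]1c1ccc(OCc2ccccc2)c(OCc2ccccc2)c1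
F3 | step 6 | (2S,3S)-3-(diazoniomethyl) analogue of F2, acetate salt | N#[N+]C[C@@H]1c2c(OCc3ccc(OCc4ccccc4)c(OCc4ccccc4)c3)cc(OCc3ccc(OCc4ccccc4)c(OCc4ccccc4)c3)cc2O[C@@H]1c1ccc(OCc2ccccc2)c(OCc2ccccc2)c1.CC(=O)[O-]
F4 | step 4 | (S)-O-acetylmandelate of (2S,3S)-7 | c1ccccc1[C@@H](C(=O)OC[C@@H]2c3c(OCc4ccc(OCc5ccccc5)c(OCc5ccccc5)c4)cc(OCc4ccc(OCc5ccccc5)c(OCc5ccccc5)c4)cc3O[C@@H]2c2ccc(OCc3ccccc3)c(OCc3ccccc3)c2)OC(C)=O
F5 | step 4 | (S)-O-acetylmandelate of the (2R,3R) mirror-image alcohol (discarded diastereomer) | c1ccccc1[C@@H](C(=O)OC[C@H]2c3c(OCc4ccc(OCc5ccccc5)c(OCc5ccccc5)c4)cc(OCc4ccc(OCc5ccccc5)c(OCc5ccccc5)c4)cc3O[C@H]2c2ccc(OCc3ccccc3)c(OCc3ccccc3)c2)OC(C)=O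
F6 | step 9 | (2R,3S,4S)-3-acetoxy-5,7-bis(benzyloxy)-4-(2-ethoxyethoxy)-2-[3,4,5-tris(benzyloxy)phenyl]-3,4-dihydro-2H-1-benzopyran | CC(=O)O[C@H]1[C@@H](OCCOCC)c2c(OCc3ccccc3)cc(OCc3ccccc3)cc2O[C@@H]1c1cc(OCc2ccccc2)c(OCc2ccccc2)c(OCc2ccccc2)c1
F7 | step 9 | 3-O-acetate (upper unit) of protected dimer 14 | c1ccccc1COc1cc(OCc3ccccc3)c2c(c1)O[C@H](c1cc(OCc3ccccc3)c(OCc3ccccc3)c(OCc3ccccc3)c1)[C@@H](OC(C)=O)[C@@H]2c1c(OCc3ccc(OCc4ccccc4)c(OCc4ccccc4)c3)cc(OCc3ccc(OCc4ccccc4)c(OCc4ccccc4)c3)c2c1O[C@H](c1ccc(OCc3ccccc3)c(OCc3ccccc3)c1)[C@H](O)C2
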